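All runs were generated by integration with made-up constants; noise was put on by code.

It is tempting to multiply the rate by the catalyst charge and stop, but partner (the limiting reagent) is also lost to the protic impurity, and how much is lost depends on how fast the catalyst reaches the conversion asked about.

| setting | beta | epsilon | flask |
|---|---|---|---|
| left-handed substrate | 0.050 M | 0.050 M | 0.050 M |
| right-handed substrate | 0.050 M | 0.050 M | 0.050 M |
| partner | 0.040 M | 0.040 M | 0.0400 M |
| protic impurity | 0.015 M | 0.015 M | 0.0150 M |
| free catalyst | 0.085 mM | 0.13 mM | 0.17 mM |
| remark | run made earlier | run made earlier |  |

| run | time / min | left-handed product / % | left-handed substrate / % |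
|---|---|---|---|
| beta | 3.00 | 2.8 | 46.9 |
| beta | 5.00 | 4.5 | 46.2 |
| beta | 8.00 | 4.8 | 45.9 |
| beta | 12.0 | 7.3 | 42.8 |
| beta | 20.0 | 8.3 | 39.4 |
| beta | 40.0 | 13.7 | 36.9 |
| epsilon | 2.50 | 5.2 | 48.7 |
| epsilon | 8.00 | 8.3 | 40.7 |
| epsilon | 12.0 | 9.9 | 40.3 |
| epsilon | 20.0 | 12.2 | 37.9 |
| epsilon | 30.0 | 12.2 | 37.3 |
| epsilon | 40.0 | 14.3 | 34.9 |

(readings scatter by 1 percentage point)

- factor on the rate of making left-handed product when 10% of the left-handed substrate and right-handed substrate together are converted if free catalyst is charged twice over
- factor on the rate when 10% of the left-handed substrate and right-handed substrate together are converted if free catalyst is charged at 0.80 mM instead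

- free catalyst is single-handed; left-handed substrate and right-handed substrate are mirror images of each other, charged as a racemate, each of them at the stated concentration
- what may be going on: partner -> decomposition product; free catalyst + left-handed substrate <-> catalyst intermediate A; partner + protic impurity -> quenched reagent; free catalyst + right-handed substrate <-> catalyst intermediate B; partner + catalyst intermediate B -> free catalyst + right-handed product; partner + catalyst intermediate A -> free catalyst + left-handed product

We take both routes to be first order in partner, so time cancels from their ratio. That leaves one race number, N: partner turned into product per partner quenched at the start.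

In the epsilon run, left-handed product first rises at 2.08 mM/min, then at 0.564 mM/min. Over interval midpoints 4.00 min apart, these scattered readings suggest partner decaying at 0.326 /min. Taking the last epsilon reading as the stall, and assuming that partner beyond the protic impurity charge became product, we read the left-handed share of product as 57.2%, so the catalytic route takes 0.0909 /min and quenching takes the rest. This gives 0.386 for epsilon, and scaling by charge gives the race number of the flask, 0.505.

Integrating, the partner quenched by conversion x is Q = H(1 − exp(−x/(NH))), where H is the impurity charge and x is 10.0 mM. As a test on other readings, though with the same share, the beta run read in the same way gives N of 0.239, against 0.252 scaled from epsilon by charge.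

For the flask, Q is 11.0 mM. Doubled, it is 7.25 mM, and at 0.80 mM it is 3.67 mM. Charge times remaining partner then gives our factors, 2.39 and 6.52.

The forecast says 2.4 and 6.4, reached “before quenching has taken as much partner”. The simulation gives 2.43 and 6.82.

    partner → decomposition product (k = 2.67 × 10⁻⁶ /s)
    free catalyst + left-handed substrate ⇌ catalyst intermediate A (K = 5.28 /M, k = 1680 /M/s)
    partner + protic impurity → quenched reagent (k = 0.262 /M/s)
    free catalyst + right-handed substrate ⇌ catalyst intermediate B (K = 34.0 /M, k = 91.7 /M/s)
    partner + catalyst intermediate B → free catalyst + right-handed product (k = 7.96 /M/s)
    partner + catalyst intermediate A → free catalyst + left-handed product (k = 70.6 /M/s)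

In the flask, quenching ran alongside the catalytic steps: by 3.00 min the protic impurity stood at 27.1% of its charge, with 10.9 mM of quenched reagent, where N gives 10.5 mM at that conversion. By 15.0 min the impurity was down to 4.26% and partner to 11.1%, and the catalytic steps ran on: at 300 min, partner stood at 0% and left-handed product at 14.6%.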